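The depside is cut at the aryl ester linking O4 of ring A to the ring B carbonyl, and ring A is traced back to methyl orsellinate. The plan exploits the fact that the methyl-bearing carbons C3 and C5 of ring A both flank O4 (C3 also adjoins O2, C5 lies para to it). These are the only carbons an orsellinate offers to bromine. One palladium-catalysed operation then exchanges both bromines for methyl groups, forming the C3–CH3 and C5–CH3 bonds and completing the hexasubstituted ring. The precursor is the 3,5-dibromo orsellinate whose O4 is a benzyl ether and whose O2 already carries the methyl group of the target.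

Key step: step 4

Remark: ring A is the methyl benzoate ring (C1 bears CO2CH3). Ring B is the formyl ring (primed locants, C1' bears the depside carbonyl). The target has no stereocentre.

Step 1
Reactants: 1 methyl 2,4-dihydroxy-6-methylbenzoate (methyl orsellinate)
Product: 2 methyl 3,5-dibromo-2,4-dihydroxy-6-methylbenzoate
Conditions: Br2 (2.2 equiv), AcOH, 15 °C → rt, dark
Reagents that add atoms: bromine, BrBr
Why: Electrophilic aromatic bromination; C3 and C5 are the only ring C–H positions and each is ortho or para to both hydroxyl groups, so two equivalents of Br2 should fill both without touching the ester or the C6 methyl.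

Step 2
Reactants: 2 methyl 3,5-dibromo-2,4-dihydroxy-6-methylbenzoate
Product: 3 methyl 4-(benzyloxy)-3,5-dibromo-2-hydroxy-6-methylbenzoate
Conditions: BnBr (1.05 equiv), K2CO3 (1.1 equiv), DMF, rt
Reagents that add atoms: benzyl bromide, BrCc1ccccc1
Why: Williamson ether synthesis under substrate control; the 4-OH, acidified by two ortho bromines and the para ester, is deprotonated first, while the 2-OH is held in a hydrogen bond to the ester carbonyl, so one equivalent of benzyl bromide should react at O4 only.

Step 3
Reactants: 3 methyl 4-(benzyloxy)-3,5-dibromo-2-hydroxy-6-methylbenzoate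
Product: 4 methyl 4-(benzyloxy)-3,5-dibromo-2-methoxy-6-methylbenzoate
Conditions: MeI (3 equiv), K2CO3 (3 equiv), DMF, 40 °C
Reagents that add atoms: iodomethane, CI
Why: Williamson O-methylation of the remaining chelated phenol, for which an excess of the small electrophile MeI in warm DMF suffices and which installs the 2-methoxy group of the target.

Step 4
Reactants: 4 methyl 4-(benzyloxy)-3,5-dibromo-2-methoxy-6-methylbenzoate; 5 trimethylboroxine
Product: 6 methyl 4-(benzyloxy)-2-methoxy-3,5,6-trimethylbenzoate
Conditions: 5 (3 equiv), Pd(OAc)2 (10 mol %), SPhos (20 mol %), K3PO4 (6 equiv), toluene/H2O (10:1), 100 °C, sealed vessel, argon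
Reagents that add atoms: trimethylboroxine, CB1OB(C)OB(C)O1
Why: Suzuki–Miyaura methylation run twice on one ring: SPhos-ligated zerovalent palladium, formed in the flask from Pd(OAc)2, inserts into a C–Br bond, the base-activated methylboron species passes its CH3 to the arylpalladium bromide, and reductive elimination forges the aryl–CH3 bond before the cycle repeats at the other bromide. The closest known reaction type is the methylation of di-ortho-substituted aryl bromides with methylboronic acid or trimethylboroxine under Pd(OAc)2/dialkylbiarylphosphine catalysis. No ring is closed and no stereocentre is created. The step needs completeness, not site selectivity, because either order of coupling converges on 6; the bulky, electron-rich ligand keeps a monoligated palladium centre active enough for two crowded, electron-rich C–Br bonds, and a palladium-bound CH3 has no β-hydrogen to lose. Excess boroxine, a little water to open it and a non-polar medium keep transmetalation ahead of hydrodebromination and of C–H palladation of the benzyl ring. Both phenolic oxygens of 4 are capped as ethers and its di-ortho-substituted methyl ester resists K3PO4, so nothing else in the substrate should react.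

Step 5
Reactants: 6 methyl 4-(benzyloxy)-2-methoxy-3,5,6-trimethylbenzoate
Product: 7 methyl 4-hydroxy-2-methoxy-3,5,6-trimethylbenzoate
Conditions: H2 (1 atm), 10% Pd/C, EtOAc/MeOH, rt
Reagents that add atoms: none
Why: Catalytic hydrogenolysis of a benzyl aryl ether; the methyl ester, the aryl methyl ether and the fully substituted ring are inert to H2 over Pd/C at ambient pressure.

Step 6
Reactants: 8 methyl 2,4-dihydroxy-3,6-dimethylbenzoate (methyl atrarate)
Product: 10 methyl 5-formyl-2,4-dihydroxy-3,6-dimethylbenzoate, via alpha-chloro ether 9 (not isolated)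
Conditions: TiCl4 (3.5 equiv), Cl2CHOCH3 (1.5 equiv), CH2Cl2, −10 °C → rt; then ice/1 M HCl
Reagents that add atoms: dichloromethyl methyl ether, COC(Cl)Cl; water, O
Why: Rieche formylation; TiCl4 bound to the phenol oxygens delivers the cation derived from dichloromethyl methyl ether to C5, the only unsubstituted ring carbon (ortho to the 4-OH, para to the 2-OH), and the α-chloro ether 9 is hydrolysed to the aldehyde on aqueous work-up.

Step 7
Reactants: 10 methyl 5-formyl-2,4-dihydroxy-3,6-dimethylbenzoate
Product: 11 methyl 5-formyl-2,4-bis(methoxymethoxy)-3,6-dimethylbenzoate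
Conditions: NaH (2.6 equiv), MOMCl (3 equiv), THF/DMF, 0 °C → rt
Reagents that add atoms: chloromethyl methyl ether, COCCl
Why: Williamson-type O-alkylation; both phenols are chelated (one to the ester, one to the aldehyde) and are therefore turned fully into phenoxides with NaH before MOMCl traps them, while the aldehyde has no α-hydrogen and is left alone.

Step 8
Reactants: 11 methyl 5-formyl-2,4-bis(methoxymethoxy)-3,6-dimethylbenzoate
Product: 12 5-formyl-2,4-bis(methoxymethoxy)-3,6-dimethylbenzoic acid
Conditions: KOH (10 equiv), DMSO/H2O (4:1), 80 °C, dilute, argon; then 1 M HCl to pH 4, 0 °C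
Reagents that add atoms: potassium hydroxide, [K+].[OH-]
Why: Saponification by acyl–oxygen cleavage of a di-ortho-substituted benzoate, which needs poorly solvated hydroxide and heat; MOM ethers are base-stable, the crowded non-enolisable aldehyde should disproportionate only slowly in dilute solution, and cold acidification to pH 4 spares the acetals.

Step 9
Reactants: 12 5-formyl-2,4-bis(methoxymethoxy)-3,6-dimethylbenzoic acid; 7 methyl 4-hydroxy-2-methoxy-3,5,6-trimethylbenzoate
Product: 13 methyl 4-{[5-formyl-2,4-bis(methoxymethoxy)-3,6-dimethylbenzoyl]oxy}-2-methoxy-3,5,6-trimethylbenzoate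
Conditions: DCC (1.5 equiv), DMAP (1 equiv), CH2Cl2, rt → 40 °C
Reagents that add atoms: none
Why: Steglich esterification; the carbodiimide activates acid 12 and DMAP relays the acyl group to the only free hydroxyl present, the 4-OH of 7, a method established for depside bonds between ortho-substituted partners and neutral enough for the MOM ethers and the aldehyde.

Step 10
Reactants: 13 methyl 4-{[5-formyl-2,4-bis(methoxymethoxy)-3,6-dimethylbenzoyl]oxy}-2-methoxy-3,5,6-trimethylbenzoate
Product: 14 methyl 4-[(5-formyl-2,4-dihydroxy-3,6-dimethylbenzoyl)oxy]-2-methoxy-3,5,6-trimethylbenzoate (CNP0316552.0)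
Conditions: TFA/CH2Cl2 (1:4), 0 °C → rt; aqueous work-up
Reagents that add atoms: none
Why: Acid-catalysed acetal cleavage; both MOM ethers lie ortho to a carbonyl group and should fall quickly in a non-nucleophilic medium that cannot transesterify the depside or the methyl ester, and since both rings are fully substituted the released formaldehyde equivalent cannot alkylate them.

Compound list
1 | methyl 2,4-dihydroxy-6-methylbenzoate (methyl orsellinate) | COC(=O)c1c(C)cc(O)cc1O | starting material
2 | methyl 3,5-dibromo-2,4-dihydroxy-6-methylbenzoate | COC(=O)c1c(C)c(Br)c(O)c(Br)c1O | intermediate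
3 | methyl 4-(benzyloxy)-3,5-dibromo-2-hydroxy-6-methylbenzoate | COC(=O)c1c(C)c(Br)c(OCc2ccccc2)c(Br)c1O | intermediate
4 | methyl 4-(benzyloxy)-3,5-dibromo-2-methoxy-6-methylbenzoate | COC(=O)c1c(C)c(Br)c(OCc2ccccc2)c(Br)c1OC | intermediate
5 | trimethylboroxine | CB1OB(C)OB(C)O1 | starting material
6 | methyl 4-(benzyloxy)-2-methoxy-3,5,6-trimethylbenzoate | COC(=O)c1c(C)c(C)c(OCc2ccccc2)c(C)c1OC | intermediate
7 | methyl 4-hydroxy-2-methoxy-3,5,6-trimethylbenzoate | COC(=O)c1c(C)c(C)c(O)c(C)c1OC | intermediate
8 | methyl 2,4-dihydroxy-3,6-dimethylbenzoate (methyl atrarate) | COC(=O)c1c(C)cc(O)c(C)c1O | starting material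
9 | methyl 5-[chloro(methoxy)methyl]-2,4-dihydroxy-3,6-dimethylbenzoate (racemic, transient) | COC(=O)c1c(C)c(C(Cl)OC)c(O)c(C)c1O | intermediate
10 | methyl 5-formyl-2,4-dihydroxy-3,6-dimethylbenzoate | COC(=O)c1c(C)c(C=O)c(O)c(C)c1O | intermediate
11 | methyl 5-formyl-2,4-bis(methoxymethoxy)-3,6-dimethylbenzoate | COC(=O)c1c(C)c(C=O)c(OCOC)c(C)c1OCOC | intermediate
12 | 5-formyl-2,4-bis(methoxymethoxy)-3,6-dimethylbenzoic acid | OC(=O)c1c(C)c(C=O)c(OCOC)c(C)c1OCOC | intermediate
13 | methyl 4-{[5-formyl-2,4-bis(methoxymethoxy)-3,6-dimethylbenzoyl]oxy}-2-methoxy-3,5,6-trimethylbenzoate | COC(=O)c1c(C)c(C)c(OC(=O)c2c(C)c(C=O)c(OCOC)c(C)c2OCOC)c(C)c1OC | intermediate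
14 | methyl 4-[(5-formyl-2,4-dihydroxy-3,6-dimethylbenzoyl)oxy]-2-methoxy-3,5,6-trimethylbenzoate | COC(=O)c1c(C)c(C)c(OC(=O)c2c(C)c(C=O)c(O)c(C)c2O)c(C)c1OC | target

Total step count: 10. Longest linear sequence: 7 (steps 1, 2, 3, 4, 5, 9, 10). The ring B branch (steps 6 to 8) joins at step 9.

Steps most likely to fail

1. Step 4.
- **Risk:** The exchange may stay incomplete. The second, more crowded oxidative addition can stall. Slow transmetalation also leaves time for hydrodebromination or for palladation of the benzyl ring.
- **Fallback:** This uses no cross-coupling. The C3 methyl comes with the starting material and the C5 carbon enters as a formyl group. Setting out from 10, hydrogenolysis of the aryl aldehyde (H2, Pd/C, AcOH) should give methyl 2,4-dihydroxy-3,5,6-trimethylbenzoate F1. Selective benzylation of the unchelated 4-OH (BnBr, K2CO3, DMF) should give methyl 4-(benzyloxy)-2-hydroxy-3,5,6-trimethylbenzoate F2. O-methylation (MeI, K2CO3, DMF) comes back to the route at 6.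

2. Step 9.
- **Risk:** Both reacting centres carry two ortho substituents. Acyl transfer to the phenol may therefore be slower than the O-to-N acyl shift of the carbodiimide adduct or than self-condensation of the acid to its anhydride.
- **Fallback:** This uses an isolated acyl halide with the smallest leaving group and an anionic nucleophile. Setting out from 12, cyanuric fluoride and pyridine in CH2Cl2 should give 5-formyl-2,4-bis(methoxymethoxy)-3,6-dimethylbenzoyl fluoride F3. This reagent leaves the aldehyde alone. The fluoride is far less prone than an acid chloride to attack by the neighbouring MOM oxygen. It then acylates 7 in THF in the presence of NaH and comes back to the route at 13.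

3. Step 8.
- **Risk:** Hydroxide attack at the shielded ester carbonyl may be very slow. The temperature then required could bring on Cannizzaro-type disproportionation of the aldehyde or base-induced condensation through the C6' methyl.
- **Fallback:** The aldehyde is postponed to the last step.
  - Setting out from 8, NaH/MOMCl should give methyl 2,4-bis(methoxymethoxy)-3,6-dimethylbenzoate F4.
  - KOH in aqueous DMSO, now with no aldehyde present, should give 2,4-bis(methoxymethoxy)-3,6-dimethylbenzoic acid F5.
  - Steglich esterification with 7 should give methyl 4-{[2,4-bis(methoxymethoxy)-3,6-dimethylbenzoyl]oxy}-2-methoxy-3,5,6-trimethylbenzoate F6.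
  - TFA in CH2Cl2 should give methyl 4-[(2,4-dihydroxy-3,6-dimethylbenzoyl)oxy]-2-methoxy-3,5,6-trimethylbenzoate F7.
  - C5' is then the only aromatic C–H in the molecule. Rieche formylation (TiCl4, Cl2CHOCH3, CH2Cl2) can therefore occur only there. It passes through methyl 4-({5-[chloro(methoxy)methyl]-2,4-dihydroxy-3,6-dimethylbenzoyl}oxy)-2-methoxy-3,5,6-trimethylbenzoate F8, which is hydrolysed on work-up, and comes back to the route at 14.

Further compounds
F1 | step 4 | methyl 2,4-dihydroxy-3,5,6-trimethylbenzoate | COC(=O)c1c(C)c(C)c(O)c(C)c1O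
F2 | step 4 | methyl 4-(benzyloxy)-2-hydroxy-3,5,6-trimethylbenzoate | COC(=O)c1c(C)c(C)c(OCc2ccccc2)c(C)c1O
F3 | step 9 | 5-formyl-2,4-bis(methoxymethoxy)-3,6-dimethylbenzoyl fluoride | O=C(F)c1c(C)c(C=O)c(OCOC)c(C)c1OCOC
F4 | step 8 | methyl 2,4-bis(methoxymethoxy)-3,6-dimethylbenzoate | COC(=O)c1c(C)cc(OCOC)c(C)c1OCOC
F5 | step 8 | 2,4-bis(methoxymethoxy)-3,6-dimethylbenzoic acid | OC(=O)c1c(C)cc(OCOC)c(C)c1OCOC
F6 | step 8 | methyl 4-{[2,4-bis(methoxymethoxy)-3,6-dimethylbenzoyl]oxy}-2-methoxy-3,5,6-trimethylbenzoate | COC(=O)c1c(C)c(C)c(OC(=O)c2c(C)cc(OCOC)c(C)c2OCOC)c(C)c1OC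
F7 | step 8 | methyl 4-[(2,4-dihydroxy-3,6-dimethylbenzoyl)oxy]-2-methoxy-3,5,6-trimethylbenzoate | COC(=O)c1c(C)c(C)c(OC(=O)c2c(C)cc(O)c(C)c2O)c(C)c1OC
F8 | step 8 | methyl 4-({5-[chloro(methoxy)methyl]-2,4-dihydroxy-3,6-dimethylbenzoyl}oxy)-2-methoxy-3,5,6-trimethylbenzoate | COC(=O)c1c(C)c(C)c(OC(=O)c2c(C)c(C(Cl)OC)c(O)c(C)c2O)c(C)c1OC
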